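The constants used here are assumed.

I decided to treat this flask as a first-order lag and to count how many time constants fit into the run.

    electrophile ⇌ dormant form (K1 = 16, k1 = 0.00772 min⁻¹)
    electrophile + nucleophile → acid set free + target (k2 = 0.0113 M⁻¹ min⁻¹)
    crystals ⇌ acid set free, rate k3*(cs3 - [acid set free]) while solid is left; crystals form when [acid set free] > cs3 (cs3 = 0.12 M, k3 = 0.199 min⁻¹)
    acid set free + free base ⇌ salt of the base, settled at all times (K4 = 35 M⁻¹)
    solid nucleophile ⇌ nucleophile, rate k5*(cs5 - [nucleophile]) while solid is left; crystals form when [nucleophile] > cs5 (cs5 = 0.079 M, k5 = 0.0209 min⁻¹)
    nucleophile + acid set free ⇌ protonated nucleophile, settled at all times (K6 = 220 M⁻¹)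

| flask | electrophile | free base | solid nucleophile | time |
|---|---|---|---|---|
| birch | 0.30 M | 1.10 equiv | 1.30 equiv | 10 h |
| maple | 0.30 M | 1.40 equiv | 1.30 equiv | 10 h |

- part of the electrophile that has reacted at the end, birch
- part of the electrophile that has reacted at the end, maple
- what raising the equivalents of free base from its lowest to its highest value here does to the part of the electrophile that has reacted (changes below 5 percentage points count as none) (it rises / no change / it falls)

- what is said of acid set free includes crystals
- crystals, solid nucleophile is a solid; its amount is given per volume of the solution
- at the start none of the solid nucleophile is in solution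
- what has gone from electrophile into another species counts as reacted, even if it can come back
- run time (birch): 10 h

1. Let k (0.00772 min⁻¹) be the forward rate constant from electrophile to dormant form, and K (16) their balance constant. The pair relaxes at the rate k(K+1)/K.

2. I multiplied that rate by the run time t. This gave N = kt(K+1)/K, the number of relaxation times in the run: 4.92.

3. I read the outcome off N. The reacted part is R = K/(K+1) × (1 − e^−N), which gave 93.4%. N holds no base, so birch and maple got the same value.

4. I tested whether one number was enough. I replaced the nucleophile curve by a mean, taken as its solubility 0.079 M. The step to target then became pseudo-first-order, a leak of 8.93 × 10⁻⁴ min⁻¹, slower than k. The leak takes a share of 10.4% of what leaves the electrophile. I took that share as lost to the balance, which adds 0.61 percentage points by my estimate.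

5. I committed to 94.0% for both flasks. The base reaches the electrophile through the nucleophile, hence through the leak. The leak's gain is smaller than the margin, so I said no change.

The forecast gave 95.3% for birch and 95.3% for maple, above my figure, and no change. Its ground was that “either base charge mops it up and the dissolved nucleophile stays near saturation”.

The simulation gave 94.7% for birch and 94.7% for maple, a change of 0 points: no change.

At the end of birch, electrophile passed forward into dormant form 8.8 times as fast as into target. The relaxation half-life of 1.41 h is short against 10 h, and at the end birch held 86.0% dormant form, 8.65% target and 5.32% electrophile. Written with that half-life, N for birch is 4.92. For birch read at 4.0 h, N is 1.97, and R gives 81.0%, where the reading stood at 83.5%.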